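**Plan**

- Retrosynthesis: the two MOM ethers and the C2–H/C3–H pair are removed first, giving a flat flavone. Ring C is then cut at C4a–C4, C4–C3 and O1–C2 into an ortho-iodophenol, carbon monoxide and phenylacetylene. The C–I bond and the aryl–geranyl bond (C6–C1′) lead back to phloroglucinol and geranyl bromide.
- Enabling feature: C4 is a lone carbonyl carbon between C4a and C3 (it is CO), and C2–C3 with phenyl ring B is phenylacetylene. O1 lies para to the geranyl-bearing C6, so the iodophenol derives from a phenol whose two ortho carbons are equivalent.
- Forward: ring A is bought as phloroglucinol and dressed (two MOM ethers, one silyl ether, lithiation between the MOM ethers and geranylation, desilylation, ortho-iodination). Ring C is then closed in one three-component operation that also brings in ring B.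
- Stereochemistry: the E alkene comes in with geranyl bromide. The single stereocentre C2 (S) is set after ring closure by a ligand-controlled copper hydride 1,4-reduction of the flavone; mild acid then frees the phenols.

Key step: step 6

Assumption: which enantiomer of DTBM-SEGPHOS gives the 2S flavanone cannot be read off safely from the 2-alkylchromone series (the CIP order at C2 changes from alkyl to phenyl); the (S) ligand is written, and the (R) ligand is used instead if a trial run shows the opposite sense.

Abbreviations: geranyl = (2E)-3,7-dimethylocta-2,6-dien-1-yl; MOM = methoxymethyl; dppf = 1,1′-bis(diphenylphosphino)ferrocene.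

**Route**

Step 1
Reactants: 1 phloroglucinol
Product: 2 3,5-bis(methoxymethoxy)phenol
Conditions: MOMCl (2.0 equiv), i-Pr2NEt, CH2Cl2–DMF, 0 °C to rt
Reagents that add atoms: chloromethyl methyl ether (MOMCl), COCCl
Why: Base-mediated O-alkylation of the phenols (Williamson-type MOM protection) with two equivalents of the chloromethyl ether should give the symmetric bis-ether as the main part of a statistical mixture, to be separated from mono- and tris-ether by chromatography.

Step 2
Reactants: 2 3,5-bis(methoxymethoxy)phenol
Product: 3 [3,5-bis(methoxymethoxy)phenoxy]tri(propan-2-yl)silane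
Conditions: i-Pr3SiCl, imidazole, DMF, rt
Reagents that add atoms: chlorotri(propan-2-yl)silane, CC(C)[Si](Cl)(C(C)C)C(C)C
Why: Imidazole-promoted silylation masks the acidic O–H before the lithiation, and the bulky silyl group shields the two ring positions beside it.

Step 3
Reactants: 3 [3,5-bis(methoxymethoxy)phenoxy]tri(propan-2-yl)silane, 4 geranyl bromide
Product: 6 [4-geranyl-3,5-bis(methoxymethoxy)phenoxy]tri(propan-2-yl)silane, via C4 aryllithium 5 (not isolated)
Conditions: n-BuLi, THF, 0 °C; then CuBr·SMe2 (10 mol %), 4, −78 °C to rt
Reagents that add atoms: none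
Why: In this directed ortho-metalation n-BuLi is held by both MOM ethers and removes the proton between them, and the aryllithium is then allylated under copper catalysis at the primary carbon of 4 (SN2 coupling; the fully substituted γ-carbon disfavours SN2′), which keeps the E geometry.

Step 4
Reactants: 6 [4-geranyl-3,5-bis(methoxymethoxy)phenoxy]tri(propan-2-yl)silane
Product: 7 4-geranyl-3,5-bis(methoxymethoxy)phenol
Conditions: Bu4NF, AcOH, THF, 0 °C
Reagents that add atoms: none
Why: Fluoride cleaves the aryl O–Si bond (desilylation) while the acetic acid buffer keeps the medium non-basic, and MOM ethers and alkenes are inert to it.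

Step 5
Reactants: 7 4-geranyl-3,5-bis(methoxymethoxy)phenol
Product: 8 4-geranyl-2-iodo-3,5-bis(methoxymethoxy)phenol
Conditions: I2 (1.0 equiv), NaHCO3, THF–H2O, 0 °C
Reagents that add atoms: iodine, [I][I]
Why: Electrophilic aromatic iodination of the phenoxide-like ring should be much faster than attack of I2 on the isolated alkenes in bicarbonate buffer, and because the para carbon is blocked and the two ortho carbons are equivalent, one equivalent of iodine can give only one mono-iodide.

Step 6
Reactants: 8 4-geranyl-2-iodo-3,5-bis(methoxymethoxy)phenol, 9 carbon monoxide, 10 phenylacetylene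
Product: 13 6-geranyl-5,7-bis(methoxymethoxy)flavone, via ortho-hydroxyaryl ynone 11 (not isolated), via diethylamino enaminone 12 (not isolated)
Conditions: PdCl2(dppf) (5 mol %), CO (20 bar), Et2NH, 120 °C
Reagents that add atoms: none
Why: Zerovalent palladium, formed in the flask from PdCl2(dppf), inserts into the C–I bond of 8, migratory insertion of CO gives an aroylpalladium iodide, and the alkynyl group of 10 (deprotonated by Et2NH at the metal) is transferred and reductively eliminated to ynone 11, which makes C4a–C4 and C4–C3. Et2NH then adds to the ynone to give the β-amino enone 12, and the neighbouring phenol oxygen attacks the same β-carbon and expels the amine, which makes O1–C2 and closes ring C in a 6-endo addition–elimination. The closest known reaction type is the palladium-catalysed carbonylative annulation of ortho-iodophenols with terminal alkynes to flavones in a secondary amine. No stereocentre is formed. The step needs carbonylative over direct alkynylation and 6-endo over 5-exo closure: the first should be secured by the copper-free system under CO pressure, in which the hindered aryl–palladium takes up CO before it meets the alkyne, the second by enaminone 12, whose electrophilic carbon is the one that becomes C2, so that no aurone can form. The site question does not arise, because in 8 the carbon para to the hydroxyl carries the geranyl chain and iodine sits on one of two equivalent ortho carbons, so only the 6-geranyl flavone can result.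

Step 7
Reactants: 13 6-geranyl-5,7-bis(methoxymethoxy)flavone
Product: 15 (2S)-6-geranyl-5,7-bis(methoxymethoxy)flavanone, via silyl enol ether 14 (not isolated)
Conditions: Cu(OAc)2 (5 mol %), (S)-DTBM-SEGPHOS (5 mol %), (EtO)2MeSiH (3 equiv), toluene, 0 °C to rt; then 1 M HCl, THF, 0 °C
Reagents that add atoms: none
Why: Proposed new method: a ligated monovalent copper hydride, made from Cu(OAc)2, the bisphosphine and the silane, should add hydride to C2 of the flavone from the face chosen by the ligand, and σ-bond metathesis of the copper enolate with the silane should give silyl enol ether 14, which blocks both 1,2-over-reduction and β-elimination of the aryloxide until cold dilute acid releases the (2S) ketone; the closest known reaction type is the copper hydride-catalysed asymmetric conjugate reduction of β,β-disubstituted enones and of 2-alkylchromones, a hydride that leaves isolated trisubstituted alkenes and MOM acetals alone.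

Step 8
Reactants: 15 (2S)-6-geranyl-5,7-bis(methoxymethoxy)flavanone
Product: 16 (2S)-6-geranyl-5,7-dihydroxyflavanone (target)
Conditions: 3 M aq. HCl, MeOH, 40 °C
Reagents that add atoms: none
Why: Acid-catalysed acetal exchange with methanol removes both MOM ethers (the one peri to the carbonyl first) under conditions commonly used on prenylated flavanones, and C2 is not at risk because ring opening to the chalcone needs base.

**Compound list**

1 | phloroglucinol (benzene-1,3,5-triol) | Oc1cc(O)cc(O)c1 | starting material
2 | 3,5-bis(methoxymethoxy)phenol | COCOc1cc(O)cc(OCOC)c1 | intermediate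
3 | [3,5-bis(methoxymethoxy)phenoxy]tri(propan-2-yl)silane | COCOc1cc(OCOC)cc(O[Si](C(C)C)(C(C)C)C(C)C)c1 | intermediate
4 | geranyl bromide, (2E)-1-bromo-3,7-dimethylocta-2,6-diene | CC(C)=CCC/C(C)=C/CBr | starting material
5 | aryllithium of 3, lithiated at the carbon between the two MOM ethers (formed in the flask) | [Li]c1c(OCOC)cc(O[Si](C(C)C)(C(C)C)C(C)C)cc1OCOC | intermediate
6 | [4-geranyl-3,5-bis(methoxymethoxy)phenoxy]tri(propan-2-yl)silane, E alkene | COCOc1cc(O[Si](C(C)C)(C(C)C)C(C)C)cc(OCOC)c1C/C=C(\C)CCC=C(C)C | intermediate
7 | 4-geranyl-3,5-bis(methoxymethoxy)phenol | COCOc1cc(O)cc(OCOC)c1C/C=C(\C)CCC=C(C)C | intermediate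
8 | 4-geranyl-2-iodo-3,5-bis(methoxymethoxy)phenol | Oc1cc(OCOC)c(C/C=C(\C)CCC=C(C)C)c(OCOC)c1I | intermediate
9 | carbon monoxide | [C-]#[O+] | starting material
10 | phenylacetylene | C#Cc1ccccc1 | starting material
11 | 1-[3-geranyl-6-hydroxy-2,4-bis(methoxymethoxy)phenyl]-3-phenylprop-2-yn-1-one (formed in the flask) | O=C(C#Cc1ccccc1)c1c(O)cc(OCOC)c(C/C=C(\C)CCC=C(C)C)c1OCOC | intermediate
12 | (2E)-3-(diethylamino)-1-[3-geranyl-6-hydroxy-2,4-bis(methoxymethoxy)phenyl]-3-phenylprop-2-en-1-one (formed in the flask; drawn E, either geometry can close) | O=C(/C=C(/N(CC)CC)c1ccccc1)c1c(O)cc(OCOC)c(C/C=C(\C)CCC=C(C)C)c1OCOC | intermediate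
13 | 6-geranyl-5,7-bis(methoxymethoxy)flavone (2-phenyl-4H-chromen-4-one core) | O=c1cc(-c2ccccc2)oc2cc(OCOC)c(C/C=C(\C)CCC=C(C)C)c(OCOC)c12 | intermediate
14 | (2S)-4-[diethoxy(methyl)silyloxy]-6-geranyl-5,7-bis(methoxymethoxy)-2-phenyl-2H-chromene (formed in the flask) | CC(C)=CCC/C(C)=C/Cc1c(OCOC)cc2c(c1OCOC)C(O[Si](C)(OCC)OCC)=C[C@@H](c1ccccc1)O2 | intermediate
15 | (2S)-6-geranyl-5,7-bis(methoxymethoxy)flavanone | CC(C)=CCC/C(C)=C/Cc1c(OCOC)cc2c(c1OCOC)C(=O)C[C@@H](c1ccccc1)O2 | intermediate
16 | (2S)-6-geranyl-5,7-dihydroxyflavanone, CNP0201748.1 | CC(C)=CCC/C(C)=C/Cc1c(O)cc2c(c1O)C(=O)C[C@@H](c1ccccc1)O2 | target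

**Step count and risks**

Total step count: 8. Longest linear sequence: 8 steps from phloroglucinol; geranyl bromide, carbon monoxide and phenylacetylene enter as bought.

The three steps most likely to fail:

1. Step 7 (the one step that goes beyond shown chemistry). Hydride transfer to C2, which carries both an oxygen and an aryl donor, may be slow. Facial selectivity may be poor. The copper enolate may also expel the aryloxide before the silane traps it, and that ring opening to a chalcone would erase C2. The fallback uses known chemistry, sets out from 13 and comes back at 15, and can carry on at most half of the material. Conjugate reduction of 13 with LiBH(s-Bu)3 in THF at −78 °C would give the lithium enolate F1. An acetic acid quench at that temperature would give racemic 6-geranyl-5,7-bis(methoxymethoxy)flavanone F2. Asymmetric transfer hydrogenation with kinetic resolution would follow, using Cp*RhCl[(R,R)-TsDPEN] or its mirror image (whichever consumes the 2R ketone), HCO2H–Et3N, EtOAc, rt, stopped just past half conversion. It would reduce the 2R half to (2R,4R)-6-geranyl-5,7-bis(methoxymethoxy)flavan-4-ol F3 (2,4-cis) and leave the 2S ketone, which is 15. Transfer hydrogenation does not touch the isolated alkenes or the MOM ethers.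

2. Step 6. Oxidative addition at the electron-rich C–I bond flanked by two oxygen substituents may be slow. Capture of the aroylpalladium by Et2NH (amide formation), or alkynylation without CO uptake followed by closure to a benzofuran, could then compete. The fallback sets out from 8 and comes back at 13, building the same ynone without palladium. Two equivalents of n-BuLi in THF at −78 °C (deprotonation, then iodine–lithium exchange) would give the lithium 2-lithiophenoxide F4. Addition to N-methoxy-N-methyl-3-phenylpropiolamide would give the chelated tetrahedral adduct F5, which collapses on cold NH4Cl work-up to ynone 11, isolated in this variant. Et2NH in EtOH at rt to 60 °C would then take 11 through enaminone 12 to flavone 13.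

3. Step 5. Iodine may attack the trisubstituted alkenes (iodoetherification with a neighbouring MOM oxygen), or iodination may run on to both ortho carbons. The fallback sets out from 6 and comes back at 8, delivering iodine to a carbanion instead of to the free arene. A second directed ortho-metalation of silyl ether 6 (s-BuLi, TMEDA, THF, −78 °C) at one of the two equivalent ring C–H positions next to a MOM ether would give aryllithium F6. A quench with I2 at −78 °C would give [4-geranyl-2-iodo-3,5-bis(methoxymethoxy)phenoxy]tri(propan-2-yl)silane F7. Desilylation under the conditions of step 4 (Bu4NF, AcOH, THF, 0 °C) would then give iodophenol 8.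

Further compounds
F1 | step 7 | lithium enolate of racemic 6-geranyl-5,7-bis(methoxymethoxy)flavanone (4-lithiooxy-2-phenyl-2H-chromene) | [Li]OC1=CC(c2ccccc2)Oc2cc(OCOC)c(C/C=C(\C)CCC=C(C)C)c(OCOC)c21
F2 | step 7 | racemic 6-geranyl-5,7-bis(methoxymethoxy)flavanone | CC(C)=CCC/C(C)=C/Cc1c(OCOC)cc2c(c1OCOC)C(=O)CC(c1ccccc1)O2
F3 | step 7 | (2R,4R)-6-geranyl-5,7-bis(methoxymethoxy)flavan-4-ol (2,4-cis) | CC(C)=CCC/C(C)=C/Cc1c(OCOC)cc2c(c1OCOC)[C@H](O)C[C@H](c1ccccc1)O2
F4 | step 6 | lithium 4-geranyl-2-lithio-3,5-bis(methoxymethoxy)phenoxide | [Li]Oc1cc(OCOC)c(C/C=C(\C)CCC=C(C)C)c(OCOC)c1[Li]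
F5 | step 6 | dilithium salt of the tetrahedral adduct of F4 with N-methoxy-N-methyl-3-phenylpropiolamide (racemic at the new carbinol carbon) | [Li]OC(C#Cc1ccccc1)(N(C)OC)c1c(O[Li])cc(OCOC)c(C/C=C(\C)CCC=C(C)C)c1OCOC
F6 | step 5 | aryllithium of 6, lithiated at the ring carbon between the silyl ether and a MOM ether | [Li]c1c(O[Si](C(C)C)(C(C)C)C(C)C)cc(OCOC)c(C/C=C(\C)CCC=C(C)C)c1OCOC
F7 | step 5 | [4-geranyl-2-iodo-3,5-bis(methoxymethoxy)phenoxy]tri(propan-2-yl)silane | Ic1c(O[Si](C(C)C)(C(C)C)C(C)C)cc(OCOC)c(C/C=C(\C)CCC=C(C)C)c1OCOC
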